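## Analysis of the target

Compound 33 (CNP0406274.1) is a bicyclo[3.3.1]nonane-2,4,9-trione. Ring A (C1–C2–C3–C4–C5–C9) holds the enolised 2-aroyl-1,3-dione, ring B (C1–C8–C7–C6–C5–C9) holds the alkyl groups, and the C9 ketone is the one-carbon bridge. There are four stereocentres: the quaternary bridgeheads C1 and C5 (one prenyl group each, locked to each other by the bridge), the quaternary C8 (methyl and 4-methylpent-3-enyl) and the tertiary C7 (prenyl). The C7 prenyl group lies on the same side of ring B as the C2–C3–C4 bridge (endo); the C8 homoprenyl chain is cis to it and the C8 methyl trans, and C1 and C8 are adjacent quaternary carbons. The four trisubstituted alkenes rule out hydrogenation, halogens, peracids and strong acid. The triketone is acidic and chelating, can lose its aroyl group by retro-Claisen cleavage, and can add its enol oxygen to a prenyl group under acid. The difficulty lies in the congestion along C1–C8–C7, in bridgehead centres that cannot be corrected after ring closure, and in functionalising C3 and C4 beside four alkenes. The strategy rests on one feature: C3 carries the 3-hydroxybenzoyl carbon and C4 an oxygen, which is what remains when an isoxazole fused across C3–C4 (aryl on the C=N carbon, ring oxygen on C4) is cut at N–O and the nitrogen is hydrolysed away.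

## Retrosynthetic reasoning

33 is traced back through its silyl ether 32 to enaminone 31 and then to isoxazole 30. The aroyl oxygen is exchanged for nitrogen and the N–O bond is re-formed. The isoxazole carries the triketone in a neutral, non-chelating form; the forward steps need an N–O reduction that spares alkenes and a hydrolysis of a vinylogous amide.

30 comes from isoxazoline 29, and 29 is cut at C3–C(aryl) and C4–O into enone 23 and nitrile oxide 28. Both bonds form in one intermolecular step, so no C3 enolate has to be acylated, and 23 has only one activated alkene. The forward reaction must put oxygen on C4 and must leave the side-chain alkenes alone. 29 is oxidised to 30 before the N–O bond is cut, because direct opening of 29 would give a C4 carbinol beside a doubly activated C3, prone to retro-aldol cleavage and dehydration.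

Nitrile oxide 28 is generated from hydroximoyl chloride 27, which goes back through oxime 26 and silyl ether 25 to aldehyde 24.

23 is the dehydro form of diketone 22; only C3 of 22 can enolise, so the position of the new alkene is not in doubt. 22 is cut at C4–C5, an intramolecular Michael addition of the ring B ketone to vinyl ketone 21. This bond is chosen because it lies at the less hindered bridgehead, and because the tether can reach C5 only from the face of the acyl group, so C5 needs no separate control. 21 is released from Mannich base 19, which adds C4 to the acetyl methyl of 18.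

18 is cut at the C1–prenyl bond: the β-diketone 17 is a soft nucleophile that can be alkylated on carbon next to quaternary C8. 17 (via aldol 16) is cut at C8–CH3 and C1–C2, a conjugate addition to enone 14 with aldol trapping. This sets C8 from C7 and places the acyl carbon on C1 without any regiochemical choice.

14 is cut at C5–prenyl, an α′-alkylation of enone 12; it is done before the acetyl group exists, since afterwards the acetyl methyl would be the kinetic site. 12 comes from 8 and bromide 9 by conjugate addition and re-oxidation through 11. The homoprenyl group enters first and the methyl second, because the second group ends up trans to the C7 prenyl group.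

8 is opened to keto aldehyde 6, and 6 is cut into aldehyde 4 and enone 5. The C7 centre is set here by a catalyst, and every later centre is derived from it. 4 comes from 1 and 2 by a Claisen rearrangement.

## Alternatives that were turned down

Alternative 1: The C1–C8 bond of ring B is cut. In the forward direction a silyl triflate Lewis acid would activate the trisubstituted epoxide of the cyclohexadiene A2; one of its two diastereotopic methyl enol ethers attacks the tertiary epoxide carbon C8 with inversion and closes ring B to give the bicyclic hydroxy ketone A1.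
- For: the most congested bond of the skeleton is made intramolecularly, the C8 configuration comes from an enantiopure epoxide, and ring A emerges differentiated. On these points it is stronger than the chosen route.
- Against: A1 has hydrogen at C1, a methylene at C2, no aroyl group at C3 and an exo hydroxyl at C7. The target then needs a bridgehead prenylation at C1, an oxidation at C2 beside four allylic systems, a C3 acylation, and replacement of the C7 oxygen by an endo prenyl group. The last of these is the weak point: substitution with inversion at this neopentyl carbon is not realistic, and a C7 radical would be trapped from the open exo face.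
- Comparison: the chosen route sets C7 first and never has to correct it, and it brings in the aroyl group and the C4 oxygen together.

Alternative 2: The C1–C2 bond of ring A is cut. Heating the silyl enol ether A4, which carries a dioxinone on C5, would release an acylketene; the enol silane carbon C1 attacks the ketene carbon and gives the enolised trione A3.
- For: the conditions are neutral, the acylketene is a strong electrophile, and ring A arrives at the trione oxidation level. No aromatisation, N–O cleavage or hydrolysis is needed afterwards, so it is stronger than the chosen route in oxidation-state economy.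
- Against: the new bond is made at C1, the bridgehead next to quaternary C8, by a tetrasubstituted enol carbon, and acylketenes can add to enol ethers through oxygen to give pyranones. A4 needs a quaternary C5 carrying an sp2 heterocycle with the right configuration relative to C7, set by intermolecular alkylation. A3 still lacks the aroyl group, so a separate C3 acylation follows.
- Comparison: the chosen route closes ring A at the less hindered C4–C5 bond and delivers the aroyl carbon and the C4 oxygen in one step.

Alternative 3: The C5–C6 bond of ring B is cut. Zerovalent palladium would ionise the allylic carbonate of the dearomatised acylphloroglucinol A6 (itself the product of a Claisen rearrangement that joins C1 to C8), and the C5 carbon of the enolised triketone would attack the allyl terminus to give the 7-methylene bicycle A5.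
- For: it is the shortest and most convergent plan. The aroyl group is present from the start, the soft triketone nucleophile is well suited to palladium allylation, and hydroboration of the exocyclic alkene from the open face could even place the C7 substituent endo. On step count it is stronger than the chosen route.
- Against: the Claisen step must create the vicinal quaternary centres C1 and C8 by attack on a fully substituted allyl terminus. Their relative configuration depends on a geometrically pure tetrasubstituted alkene, and their absolute configuration needs an enantioselective dearomatisation with little precedent. C7 arrives as a methylene, so the prenyl group and the C7 centre still have to be built on the acidic triketone.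
- Comparison: the chosen route is longer, but every stereocentre is set by a well-understood step, and the risk is concentrated in one cycloaddition whose new stereocentres are erased.

Key step: step 16

## Route

Remark: 32 and 33 are written as the C4 enol, one of the rapidly interconverting tautomers of the triketone. Ring positions are referred to by the numbering of 33 (C1–C9); α is the face of ring B that carries the C7 prenyl group and β the opposite face, also in the names of the monocyclic intermediates.

Step 1
Reactants: 1 2-methylbut-3-en-2-ol; 2 ethyl vinyl ether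
Product: 4 5-methylhex-4-enal, via allyl vinyl ether 3 (not isolated)
Conditions: H3PO4 (cat.), neat, 150 °C, sealed vessel
Reagents that add atoms: none
Why: Acid-catalysed vinyl transfer gives the allyl vinyl ether 3, which undergoes a Claisen [3,3] rearrangement under the same conditions; the tertiary C–O bond is traded for a C–C bond and the trisubstituted alkene.

Step 2
Reactants: 4 5-methylhex-4-enal; 5 but-3-en-2-one
Product: 6 (R)-2-(3-methylbut-2-en-1-yl)-5-oxohexanal
Conditions: (R)-2-[methoxy(diphenyl)methyl]pyrrolidine (5 mol%), ethyl 3,4-dihydroxybenzoate (20 mol%), neat, 4 °C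
Reagents that add atoms: none
Why: Enamine-catalysed Michael addition of an aldehyde to a vinyl ketone; the diarylmethyl group of the catalyst shields one face of the (E)-enamine, and the (R)-catalyst is the enantiomer that leads 5 to the face giving the (R)-aldehyde, the future C7 centre.

Step 3
Reactants: 6 (R)-2-(3-methylbut-2-en-1-yl)-5-oxohexanal
Product: 8 (R)-4-(3-methylbut-2-en-1-yl)cyclohex-2-en-1-one, via aldol adduct 7 (not isolated)
Conditions: LiOH (cat.), i-PrOH, rt
Reagents that add atoms: none
Why: Intramolecular aldol condensation: the methyl ketone enolate adds to the aldehyde (6-enolexo-exo-trig) and the aldol 7 loses water by E1cB. Ring closure is expected to be faster than epimerisation of the aldehyde α-carbon, which becomes the γ-carbon of the enone.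

Step 4
Reactants: 8 (R)-4-(3-methylbut-2-en-1-yl)cyclohex-2-en-1-one; 9 5-bromo-2-methylpent-2-ene
Product: 11 trimethyl{[(3R,4R)-3-(4-methylpent-3-en-1-yl)-4-(3-methylbut-2-en-1-yl)cyclohex-1-en-1-yl]oxy}silane, via Grignard reagent 10 (not isolated)
Conditions: 9, Mg, THF, rt; then 8, CuBr·SMe2 (10 mol%), Me3SiCl, THF, −78 °C; Et3N
Reagents that add atoms: chlorotrimethylsilane C[Si](C)(C)Cl
Why: Copper-catalysed conjugate addition of 10, accelerated by the silyl chloride; the nucleophile enters anti to the C7 prenyl group and the enolate is silylated on oxygen, which fixes the enol ether toward C1. The new C8 centre is temporary.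

Step 5
Reactants: 11 silyl enol ether
Product: 12 (R)-3-(4-methylpent-3-en-1-yl)-4-(3-methylbut-2-en-1-yl)cyclohex-2-en-1-one
Conditions: Pd(OAc)2 (1.05 equiv), MeCN, rt
Reagents that add atoms: none
Why: Saegusa–Ito oxidation: divalent palladium adds to the enol ether at C1 and β-hydride elimination toward C8 returns the enone with the homoprenyl group in place; the γ-centre C7 is not touched.

Step 6
Reactants: 12 enone; 13 1-bromo-3-methylbut-2-ene
Product: 14 (4S)-3-(4-methylpent-3-en-1-yl)-4,6-bis(3-methylbut-2-en-1-yl)cyclohex-2-en-1-one (C6 epimers)
Conditions: LiN(i-Pr)2, THF, −78 °C; then 13, −78 → −20 °C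
Reagents that add atoms: none
Why: Kinetic deprotonation at the α′-carbon (C5 of 33) gives the cross-conjugated dienolate, which is alkylated by 13 in an SN2 reaction. The new centre needs no control, since it is planarised again in step 11; the descriptor at C4 changes only through substituent priority.

Step 7
Reactants: 14 diprenyl enone
Product: 16 2-(1-hydroxyethyl)-3β-methyl-3α-(4-methylpent-3-en-1-yl)-4α,6-bis(3-methylbut-2-en-1-yl)cyclohexan-1-one, via magnesium enolate 15 (not isolated)
Conditions: MeMgBr, CuBr·SMe2 (10 mol%), THF, −40 → 0 °C; then MeCHO, −78 °C; H2O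
Reagents that add atoms: methylmagnesium bromide C[Mg]Br; acetaldehyde CC=O
Why: Copper-catalysed 1,4-addition of the methyl group anti to the pseudoaxial C7 prenyl group sets the quaternary C8 centre (methyl β, homoprenyl α). The regiodefined enolate 15 then adds to the aldehyde at C1 in an aldol reaction; the carbinol and C1 centres are uncontrolled and are removed in steps 8 and 9.

Step 8
Reactants: 16 aldol
Product: 17 2-acetyl-3β-methyl-3α-(4-methylpent-3-en-1-yl)-4α,6-bis(3-methylbut-2-en-1-yl)cyclohexan-1-one
Conditions: Dess–Martin periodinane, CH2Cl2, 0 °C → rt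
Reagents that add atoms: none
Why: Dess–Martin oxidation of the secondary alcohol gives the β-diketone, which rests as its enol; the alkenes are inert to the periodinane.

Step 9
Reactants: 17 β-diketone
Product: 18 2α-acetyl-3β-methyl-3α-(4-methylpent-3-en-1-yl)-2β,4α,6-tris(3-methylbut-2-en-1-yl)cyclohexan-1-one
Conditions: NaH, THF, 0 °C; then prenyl acetate, Pd(PPh3)4 (5 mol%), THF, 50 °C
Reagents that add atoms: 3-methylbut-2-en-1-yl acetate CC(C)=CCOC(C)=O
Why: Tsuji–Trost allylation: the sodium enolate attacks the π-prenyl complex of palladium at its unsubstituted terminus, and any O-prenyl enol ether re-ionises, so the C-alkylated product accumulates. Attack at C1 is expected on the β face, anti to the axial C8 homoprenyl chain and without a syn-axial contact to the C7 prenyl group, which leaves the acetyl group cis to the C7 prenyl group.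

Step 10
Reactants: 18 C1-prenyl diketone
Product: 19 2α-[3-(dimethylamino)propanoyl]-3β-methyl-3α-(4-methylpent-3-en-1-yl)-2β,4α,6-tris(3-methylbut-2-en-1-yl)cyclohexan-1-one
Conditions: LiN(i-Pr)2, THF, −78 °C; then Me2N=CH2 I, −78 °C → rt
Reagents that add atoms: N,N-dimethylmethyleneiminium iodide C=[N+](C)C.[I-]
Why: Kinetic enolisation of the acetyl methyl (the only unhindered acidic site, C1 being quaternary and C5–H tertiary) and Mannich reaction with the iminium salt add the future C4 as an aminomethyl group.

Step 11
Reactants: 19 Mannich base
Product: 22 (1R,5S,7S,8S)-8-methyl-8-(4-methylpent-3-en-1-yl)-1,5,7-tris(3-methylbut-2-en-1-yl)bicyclo[3.3.1]nonane-2,9-dione, via ammonium iodide 20 (not isolated), via vinyl ketone 21 (not isolated)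
Conditions: MeI, Et2O, rt; then KOt-Bu, THF/t-BuOH, 0 °C → rt
Reagents that add atoms: none
Why: N-methylation makes the amine a leaving group and base-induced E1cB elimination releases vinyl ketone 21; the C5 enolate of the ring ketone, the only enolate that can form, adds to its terminus in a 6-endo-trig intramolecular Michael reaction. The tether reaches C5 only from the α face, so the C5 prenyl group is forced to the β face and the new bridge is cis to the C7 prenyl group.

Step 12
Reactants: 22 bicyclic diketone
Product: 23 (1R,5S,7S,8S)-8-methyl-8-(4-methylpent-3-en-1-yl)-1,5,7-tris(3-methylbut-2-en-1-yl)bicyclo[3.3.1]non-3-ene-2,9-dione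
Conditions: LiN(i-Pr)2, THF, −78 °C; then PhS(Cl)=N-t-Bu, −78 °C
Reagents that add atoms: none
Why: Mukaiyama dehydrogenation: the lithium enolate at C3, the only enolisable position, is sulfenylated on carbon by the sulfinimidoyl chloride and the adduct eliminates syn at low temperature to the C3=C4 enone, without an oxidant that could touch the side chains.

Step 13
Reactants: 24 3-hydroxybenzaldehyde
Product: 25 3-(tert-butyldimethylsilyloxy)benzaldehyde
Conditions: t-BuMe2SiCl, imidazole, DMF, rt
Reagents that add atoms: tert-butylchlorodimethylsilane CC(C)(C)[Si](C)(C)Cl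
Why: Silylation of the phenol keeps it from reacting with the nitrile oxide and the oxidant used later.

Step 14
Reactants: 25 silyl ether aldehyde
Product: 26 (E)-3-(tert-butyldimethylsilyloxy)benzaldehyde oxime
Conditions: NH2OH·HCl, NaOAc, EtOH/H2O, rt
Reagents that add atoms: hydroxylamine hydrochloride Cl.NO
Why: Condensation of the aldehyde with hydroxylamine under acetate buffer, mild enough for the aryl silyl ether.

Step 15
Reactants: 26 oxime
Product: 27 (Z)-3-(tert-butyldimethylsilyloxy)-N-hydroxybenzimidoyl chloride
Conditions: N-chlorosuccinimide, DMF, rt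
Reagents that add atoms: N-chlorosuccinimide O=C1CCC(=O)N1Cl
Why: Electrophilic chlorination of the aldoxime carbon gives the hydroximoyl chloride, the storable precursor of the nitrile oxide.

Step 16
Reactants: 23 bicyclic enone; 27 hydroximoyl chloride
Product: 29 isoxazoline fused at C3–C4 (aryl on the C=N carbon bonded to C3 and ring oxygen on C4 with cis hydrogens at C3 and C4), via nitrile oxide 28 (not isolated)
Conditions: 27 (3 equiv), Et3N (slow addition), CH2Cl2, rt → 40 °C
Reagents that add atoms: none
Why: Et3N removes HCl from 27 to give nitrile oxide 28, which adds to the C3=C4 bond of 23 in a concerted, asynchronous [3+2] cycloaddition; the closest known reactions are the additions of aryl nitrile oxides to cyclopentenone and cyclohexenone, which give 4-acyl-2-isoxazolines. The isoxazoline ring is closed by the cycloaddition itself, the C3–C(aryl) and C4–O bonds forming suprafacially on both partners, not by a chain cyclisation. The oxygen terminus of the dipole has the larger HOMO coefficient and bonds to the enone β-carbon C4, which has the larger LUMO coefficient; sterically the bare oxygen also fits next to quaternary C5, while the aryl-bearing carbon takes the more open C3. The new centres C3 and C4 are cis because the addition is suprafacial, and the dipole should approach the face of ring A that is syn to the C9 carbonyl, the other face being covered by ring B and its endo C7 prenyl group; neither centre survives step 17, so this preference is not required. What is required is reaction at the conjugated cis-disubstituted alkene in preference to the four trisubstituted side-chain alkenes; this is secured by the low reactivity of unactivated trisubstituted alkenes toward nitrile oxides and by the lowered LUMO of the enone. Slow addition of base keeps the concentration of 28 low, so that dimerisation to the furoxan does not outrun addition to the hindered enone.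

Step 17
Reactants: 29 isoxazoline
Product: 30 isoxazole fused at C3–C4
Conditions: DDQ, toluene, 80 °C
Reagents that add atoms: none
Why: Dehydrogenation by a quinone: the C3–H is activated by the C2 ketone and the C=N bond and enolises; hydride loss from C4, assisted by the ring oxygen, then gives the aromatic isoxazole and erases both new stereocentres.

Step 18
Reactants: 30 isoxazole
Product: 31 enaminone (C2 and C4 ketones with an amino(aryl)methylene group at C3)
Conditions: Mo(CO)6, MeCN/H2O, 80 °C
Reagents that add atoms: none
Why: Mo(CO)6 binds the ring nitrogen and cleaves the weak N–O bond reductively, water supplying the protons; ketones, alkenes and the silyl ether do not react with this reagent.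

Step 19
Reactants: 31 enaminone
Product: 32 silyl ether of the target
Conditions: 1 M HCl, THF, 40 °C
Reagents that add atoms: water O
Why: Acid hydrolysis of the vinylogous amide: O-protonation makes the aryl-bearing carbon iminium-like, water adds and ammonia leaves as its salt, which unveils the 2-aroyl-1,3-dione as its enol.

Step 20
Reactants: 32 silyl ether
Product: 33 (1S,5S,7S,8S)-4-hydroxy-3-(3-hydroxybenzoyl)-8-methyl-8-(4-methylpent-3-en-1-yl)-1,5,7-tris(3-methylbut-2-en-1-yl)bicyclo[3.3.1]non-3-ene-2,9-dione
Conditions: HF·pyridine, pyridine, THF, 0 °C → rt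
Reagents that add atoms: none
Why: Fluoride cleaves the aryl silyl ether through pentacoordinate silicon; the buffered reagent leaves the acidic triketone and the prenyl groups alone.

## Compound list

1 | 2-methylbut-3-en-2-ol | C=CC(C)(C)O | starting material
2 | ethyl vinyl ether | C=COCC | starting material
3 | 3-methyl-3-(vinyloxy)but-1-ene | C=COC(C)(C)C=C | intermediate (not isolated)
4 | 5-methylhex-4-enal | CC(C)=CCCC=O | intermediate
5 | but-3-en-2-one | CC(=O)C=C | starting material
6 | (R)-2-(3-methylbut-2-en-1-yl)-5-oxohexanal | O=C[C@@H](CC=C(C)C)CCC(C)=O | intermediate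
7 | (4R)-3-hydroxy-4-(3-methylbut-2-en-1-yl)cyclohexan-1-one, C3 epimers | O=C1CC(O)[C@@H](CC=C(C)C)CC1 | intermediate (not isolated)
8 | (R)-4-(3-methylbut-2-en-1-yl)cyclohex-2-en-1-one | O=C1C=C[C@@H](CC=C(C)C)CC1 | intermediate
9 | 5-bromo-2-methylpent-2-ene | CC(C)=CCCBr | starting material
10 | (4-methylpent-3-en-1-yl)magnesium bromide | CC(C)=CCC[Mg]Br | intermediate (not isolated)
11 | trimethyl{[(3R,4R)-3-(4-methylpent-3-en-1-yl)-4-(3-methylbut-2-en-1-yl)cyclohex-1-en-1-yl]oxy}silane | C[Si](C)(C)OC1=C[C@H](CCC=C(C)C)[C@@H](CC=C(C)C)CC1 | intermediate
12 | (R)-3-(4-methylpent-3-en-1-yl)-4-(3-methylbut-2-en-1-yl)cyclohex-2-en-1-one | O=C1C=C(CCC=C(C)C)[C@@H](CC=C(C)C)CC1 | intermediate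
13 | 1-bromo-3-methylbut-2-ene (prenyl bromide) | CC(C)=CCBr | starting material
14 | (4S)-3-(4-methylpent-3-en-1-yl)-4,6-bis(3-methylbut-2-en-1-yl)cyclohex-2-en-1-one, C6 epimers (C6 left open in the SMILES) | O=C1C=C(CCC=C(C)C)[C@@H](CC=C(C)C)CC1CC=C(C)C | intermediate
15 | bromomagnesium enolate (toward C2) of 3β-methyl-3α-(4-methylpent-3-en-1-yl)-4α,6-bis(3-methylbut-2-en-1-yl)cyclohexan-1-one | Br[Mg]OC1=C[C@@](C)(CCC=C(C)C)[C@@H](CC=C(C)C)CC1CC=C(C)C | intermediate (not isolated)
16 | 2-(1-hydroxyethyl)-3β-methyl-3α-(4-methylpent-3-en-1-yl)-4α,6-bis(3-methylbut-2-en-1-yl)cyclohexan-1-one, epimers at C2, C6 and the carbinol carbon | O=C1C(C(C)O)[C@@](C)(CCC=C(C)C)[C@@H](CC=C(C)C)CC1CC=C(C)C | intermediate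
17 | 2-acetyl-3β-methyl-3α-(4-methylpent-3-en-1-yl)-4α,6-bis(3-methylbut-2-en-1-yl)cyclohexan-1-one (enolised; C6 epimers) | O=C1C(C(C)=O)[C@@](C)(CCC=C(C)C)[C@@H](CC=C(C)C)CC1CC=C(C)C | intermediate
18 | 2α-acetyl-3β-methyl-3α-(4-methylpent-3-en-1-yl)-2β,4α,6-tris(3-methylbut-2-en-1-yl)cyclohexan-1-one (C6 epimers) | O=C1[C@@](CC=C(C)C)(C(C)=O)[C@@](C)(CCC=C(C)C)[C@@H](CC=C(C)C)CC1CC=C(C)C | intermediate
19 | 2α-[3-(dimethylamino)propanoyl]-3β-methyl-3α-(4-methylpent-3-en-1-yl)-2β,4α,6-tris(3-methylbut-2-en-1-yl)cyclohexan-1-one (C6 epimers) | O=C1[C@@](CC=C(C)C)(C(=O)CCN(C)C)[C@@](C)(CCC=C(C)C)[C@@H](CC=C(C)C)CC1CC=C(C)C | intermediate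
20 | trimethylammonium iodide of 19 | O=C1[C@@](CC=C(C)C)(C(=O)CC[N+](C)(C)C)[C@@](C)(CCC=C(C)C)[C@@H](CC=C(C)C)CC1CC=C(C)C.[I-] | intermediate (not isolated)
21 | 2α-acryloyl-3β-methyl-3α-(4-methylpent-3-en-1-yl)-2β,4α,6-tris(3-methylbut-2-en-1-yl)cyclohexan-1-one (C6 epimers) | O=C1[C@@](CC=C(C)C)(C(=O)C=C)[C@@](C)(CCC=C(C)C)[C@@H](CC=C(C)C)CC1CC=C(C)C | intermediate (not isolated)
22 | (1R,5S,7S,8S)-8-methyl-8-(4-methylpent-3-en-1-yl)-1,5,7-tris(3-methylbut-2-en-1-yl)bicyclo[3.3.1]nonane-2,9-dione | CC(C)=CCC[C@@]1(C)[C@@H](CC=C(C)C)C[C@]2(CC=C(C)C)C(=O)[C@@]1(CC=C(C)C)C(=O)CC2 | intermediate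
23 | (1R,5S,7S,8S)-8-methyl-8-(4-methylpent-3-en-1-yl)-1,5,7-tris(3-methylbut-2-en-1-yl)bicyclo[3.3.1]non-3-ene-2,9-dione | CC(C)=CCC[C@@]1(C)[C@@H](CC=C(C)C)C[C@]2(CC=C(C)C)C(=O)[C@@]1(CC=C(C)C)C(=O)C=C2 | intermediate
24 | 3-hydroxybenzaldehyde | O=Cc1cccc(O)c1 | starting material
25 | 3-(tert-butyldimethylsilyloxy)benzaldehyde | O=Cc1cccc(O[Si](C)(C)C(C)(C)C)c1 | intermediate
26 | (E)-3-(tert-butyldimethylsilyloxy)benzaldehyde oxime | O/N=C/c1cccc(O[Si](C)(C)C(C)(C)C)c1 | intermediate
27 | (Z)-3-(tert-butyldimethylsilyloxy)-N-hydroxybenzimidoyl chloride | O/N=C(\Cl)c1cccc(O[Si](C)(C)C(C)(C)C)c1 | intermediate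
28 | 3-(tert-butyldimethylsilyloxy)benzonitrile oxide | [O-][N+]#Cc1cccc(O[Si](C)(C)C(C)(C)C)c1 | intermediate (not isolated)
29 | isoxazoline fused at C3–C4 of 23: C3 bonded to the C=N carbon that bears the 3-silyloxyphenyl group, C4 bonded to the ring oxygen, H at C3 and C4 cis and directed toward ring B | CC(C)=CCC[C@@]1(C)[C@@H](CC=C(C)C)C[C@]2(CC=C(C)C)C(=O)[C@@]1(CC=C(C)C)C(=O)[C@H]1C(c3cccc(O[Si](C)(C)C(C)(C)C)c3)=NO[C@H]12 | intermediate
30 | isoxazole fused at C3–C4 (3-aryl, oxygen on C4), C2 and C9 ketones | CC(C)=CCC[C@@]1(C)[C@@H](CC=C(C)C)C[C@]2(CC=C(C)C)C(=O)[C@@]1(CC=C(C)C)C(=O)c1c(-c3cccc(O[Si](C)(C)C(C)(C)C)c3)noc12 | intermediate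
31 | 3-[amino(3-silyloxyphenyl)methylene]bicyclo[3.3.1]nonane-2,4,9-trione (enaminone; geometry of the exocyclic alkene open) | CC(C)=CCC[C@@]1(C)[C@@H](CC=C(C)C)C[C@]2(CC=C(C)C)C(=O)[C@@]1(CC=C(C)C)C(=O)C(=C(N)c1cccc(O[Si](C)(C)C(C)(C)C)c1)C2=O | intermediate
32 | tert-butyldimethylsilyl ether of 33 at the phenol | CC(C)=CCC[C@@]1(C)[C@@H](CC=C(C)C)C[C@]2(CC=C(C)C)C(=O)[C@@]1(CC=C(C)C)C(=O)C(C(=O)c1cccc(O[Si](C)(C)C(C)(C)C)c1)=C2O | intermediate
33 | (1S,5S,7S,8S)-4-hydroxy-3-(3-hydroxybenzoyl)-8-methyl-8-(4-methylpent-3-en-1-yl)-1,5,7-tris(3-methylbut-2-en-1-yl)bicyclo[3.3.1]non-3-ene-2,9-dione (CNP0406274.1) | CC(C)=CCC[C@@]1(C)[C@@H](CC=C(C)C)C[C@]2(CC=C(C)C)C(=O)[C@@]1(CC=C(C)C)C(=O)C(C(=O)c1cccc(O)c1)=C2O | target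

## Step count and least certain steps

Total step count: 20. Longest linear sequence: 17 steps (steps 1–12 and 16–20); steps 13–15 form the three-step side branch.

**Step 16 (key step).** The most likely failures are dimerisation of the nitrile oxide before it reaches the hindered, neopentyl-flanked enone, and reversal of the regiochemistry, which would put the aryl carbon on C4. Fallback, setting out from 23:
- Nucleophilic epoxidation (t-BuOOH, DBU, CH2Cl2), which touches only the enone, would give the epoxy ketone F1.
- Isomerisation with Pd(PPh3)4 and 1,2-bis(diphenylphosphino)ethane in toluene at 100 °C would give the enolised 1,3-dione F2.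
- The sodium enolate of F2 would then be treated with 27: C3 attacks the nitrile oxide carbon, the oxime oxygen closes onto a ring carbonyl and water is lost. This comes back to the route at 30.
- The regioisomeric isoxazole F3 (closure onto C2) may form as well; on N–O cleavage it gives the same enaminone 31.
- In this fallback the C4 oxygen comes from the epoxide and the C3–C(aryl) bond from an enolate addition, so neither depends on the regiochemistry of a cycloaddition.

**Step 9.** O-prenylation, attack at the tertiary allyl terminus, or too small a facial bias at C1 may intervene, because the nucleophilic carbon is flanked by quaternary C8. Fallback, setting out from 17: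
- O-allylation (allyl bromide, K2CO3, acetone) would give the allyl enol ether F4.
- Heating (toluene, 140 °C) moves the allyl group to C1 by Claisen rearrangement, an intramolecular delivery, and gives the C1-allyl diketone F5.
- Cross-metathesis with 2-methylbut-2-ene (second-generation Grubbs catalyst) converts allyl into prenyl and comes back to 18.

**Step 11.** Retro-Claisen loss of the acyl group from the non-enolisable β-diketone, or polymerisation of the vinyl ketone, may outrun ring closure by the hindered C5 enolate. Fallback, setting out from 18:
- Kinetic deprotonation of the acetyl methyl and C-formylation with 2,2,2-trifluoroethyl formate would give the hydroxymethylene ketone F6.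
- Acid (camphorsulfonic acid, toluene, 60 °C) lets the C9 enol add to the formyl carbon and the aldol lose water.
- This intramolecular aldol condensation comes back to the route at 23 and bypasses 19–22.

**Step 17.** Hydride abstraction from allylic positions of the side chains, or incomplete dehydrogenation, may occur because the quinone is used hot. Fallback, setting out from 29:
- LiN(SiMe3)2 (THF, −78 °C) and PhSeCl would give the C3 selenide F7; selenium takes the place of the C3 hydrogen because the ring fusion must stay cis.
- NaIO4 (THF/H2O) oxidises selenium, and the selenoxide eliminates syn with the C4 hydrogen, which comes back to 30.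

**Step 19.** The doubly vinylogous amide may resist hydrolysis, and forcing acid would bring addition of the enol oxygen to a prenyl alkene. Fallback, setting out from 29 and bypassing 30 and 31:
- Mo(CO)6 in wet MeCN cleaves the N–O bond of the isoxazoline; the resulting β-hydroxy imine is an ordinary ketimine and hydrolyses on work-up to the β-hydroxy ketone F8.
- Dess–Martin oxidation of the C4 carbinol comes back to 32.
- The price is the retro-aldol sensitivity of F8, which is why this is not the first choice.

## Further compounds

F1 | step 16 | 3,4-epoxide of 23 (oxygen on the face syn to C9) | CC(C)=CCC[C@@]1(C)[C@@H](CC=C(C)C)C[C@]2(CC=C(C)C)C(=O)[C@@]1(CC=C(C)C)C(=O)[C@H]1O[C@H]12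
F2 | step 16 | enolised bicyclo[3.3.1]nonane-2,4,9-trione without the C3 aroyl group | CC(C)=CCC[C@@]1(C)[C@@H](CC=C(C)C)C[C@]2(CC=C(C)C)C(=O)[C@@]1(CC=C(C)C)C(=O)C=C2O
F3 | step 16 | regioisomeric isoxazole fused at C2–C3 (oxygen on C2, C4 ketone) | CC(C)=CCC[C@@]1(C)[C@@H](CC=C(C)C)C[C@]2(CC=C(C)C)C(=O)[C@@]1(CC=C(C)C)c1onc(-c3cccc(O[Si](C)(C)C(C)(C)C)c3)c1C2=O
F4 | step 9 | O-allyl enol ether of 17 | C=CCOC1=C(C(C)=O)[C@@](C)(CCC=C(C)C)[C@@H](CC=C(C)C)CC1CC=C(C)C
F5 | step 9 | C1-allyl analogue of 18 | O=C1[C@@](CC=C)(C(C)=O)[C@@](C)(CCC=C(C)C)[C@@H](CC=C(C)C)CC1CC=C(C)C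
F6 | step 11 | hydroxymethylene ketone from 18 (3-hydroxyacryloyl group at C1) | O=C1[C@@](CC=C(C)C)(C(=O)C=CO)[C@@](C)(CCC=C(C)C)[C@@H](CC=C(C)C)CC1CC=C(C)C
F7 | step 17 | C3-phenylselanyl isoxazoline | CC(C)=CCC[C@@]1(C)[C@@H](CC=C(C)C)C[C@]2(CC=C(C)C)C(=O)[C@@]1(CC=C(C)C)C(=O)[C@@]1([Se]c3ccccc3)C(c3cccc(O[Si](C)(C)C(C)(C)C)c3)=NO[C@H]12
F8 | step 19 | C4-hydroxy C3-aroyl diketone (β-hydroxy ketone; C3 open) | CC(C)=CCC[C@@]1(C)[C@@H](CC=C(C)C)C[C@]2(CC=C(C)C)C(=O)[C@@]1(CC=C(C)C)C(=O)C(C(=O)c1cccc(O[Si](C)(C)C(C)(C)C)c1)[C@H]2O
A1 | alternative 1 | bicyclic C7-hydroxy C9-ketone with C4 methyl enol ether | CC(C)=CCC[C@@]1(C)[C@H](O)C[C@]2(CC=C(C)C)C(=O)[C@H]1CC=C2OC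
A2 | alternative 1 | 1,5-dimethoxycyclohexa-1,4-diene with prenyl and epoxide tether on C5 | CC(C)=CCC[C@@]1(C)O[C@@H]1CC1(CC=C(C)C)C(OC)=CCC=C1OC
A3 | alternative 2 | enolised bicyclo[3.3.1]nonane-2,4,9-trione lacking the C3 aroyl group | CC(C)=CCC[C@@]1(C)[C@@H](CC=C(C)C)C[C@]2(CC=C(C)C)C(=O)[C@@]1(CC=C(C)C)C(=O)C=C2O
A4 | alternative 2 | ring B silyl enol ether with a dioxinone on C5 | CC(C)=CCC[C@@]1(C)[C@@H](CC=C(C)C)C[C@@](CC=C(C)C)(C2=CC(=O)OC(C)(C)O2)C(O[Si](C)(C)C(C)(C)C)=C1CC=C(C)C
A5 | alternative 3 | 7-methylene bicyclo[3.3.1]nonane trione, aryl silyl ether | CC(C)=CCC[C@@]1(C)C(=C)C[C@]2(CC=C(C)C)C(=O)[C@@]1(CC=C(C)C)C(=O)C(C(=O)c1cccc(O[Si](C)(C)C(C)(C)C)c1)=C2O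
A6 | alternative 3 | dearomatised acylphloroglucinol with allylic carbonate side chain on C1 | COC(=O)OCC(=C)[C@](C)(CCC=C(C)C)[C@]1(CC=C(C)C)C(=O)C(C(=O)c2cccc(O[Si](C)(C)C(C)(C)C)c2)=C(O)C(CC=C(C)C)=C1O
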